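## Retrosynthetic overview

- The benzylic C–OH bond of the target is made last, by hydrolysis of a para-hydroxybenzyl bromide. That bromide comes from the aryl–CH3 group of a tri-O-methylated diarylmethane by phenol-gated ipso-bromination, dehydrobromination to a quinone methide and BBr3 treatment, all in one pot.
- The diarylmethane comes from a Friedel–Crafts benzylation of 2-bromo-6-methoxy-4-methylphenol with (3-bromo-4,5-dimethoxyphenyl)methanol. The CH3 group is a non-ionisable placeholder for CH2OH, so the nucleophile cannot self-condense.
- The two partners come from creosol (Br2) and from 3-bromo-4,5-dimethoxybenzaldehyde (NaBH4).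
- No ring is formed; both benzene rings (ring A from creosol, ring B from the aldehyde) are bought.

Assumption: the target has no stereocentre or other stereo element, so it is achiral, no stereocontrol is needed, and all SMILES are written without stereodescriptors.

## Route

Step 1
Reactants: 1 2-methoxy-4-methylphenol (creosol)
Product: 2 2-bromo-6-methoxy-4-methylphenol
Conditions: Br2 (1.0 equiv), CH2Cl2, −20 to 0 °C
Reagents that add atoms: bromine, BrBr
Why: Electrophilic aromatic bromination: the free OH is the strongest director and its para position is blocked by CH3, so bromine enters ortho to OH (as in vanillin to 5-bromovanillin), and one equivalent at low temperature avoids a second bromination.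

Step 2
Reactants: 3 3-bromo-4,5-dimethoxybenzaldehyde
Product: 4 (3-bromo-4,5-dimethoxyphenyl)methanol
Conditions: NaBH4 (0.5 equiv), MeOH, 0 °C to rt
Reagents that add atoms: none
Why: NaBH4 hydride reduction of the aldehyde; the aryl bromide and the methyl ethers are inert.

Step 3
Reactants: 2 2-bromo-6-methoxy-4-methylphenol (2 equiv); 4 (3-bromo-4,5-dimethoxyphenyl)methanol
Product: 5 2-bromo-3-[(3-bromo-4,5-dimethoxyphenyl)methyl]-6-methoxy-4-methylphenol
Conditions: CF3SO3H (5 mol%), (CF3)2CHOH, 0 °C to rt, 4 added over 2 h
Reagents that add atoms: none
Why: Dehydrative Friedel–Crafts benzylation: acid ionises 4 (loss of water) to a para-methoxy-stabilised benzyl cation that attacks 2 at C3, para to its OMe (all positions ortho and para to OH are blocked and O-benzylation is reversible under acid), while the CH3 of 2 cannot ionise and the excess of 2 suppresses a second benzylation on ring B.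

Step 4
Reactants: 5 2-bromo-3-[(3-bromo-4,5-dimethoxyphenyl)methyl]-6-methoxy-4-methylphenol
Product: 10 5-hydroxyisoavrainvilleol, via bromodienone 6 (not isolated), via quinone methide 7 (not isolated), via benzylic bromide 8 (not isolated), via tetraol bromide 9 (not isolated)
Conditions: one pot under argon: Br2 (1.0 equiv), CH2Cl2, −78 °C; i-Pr2NEt (2.2 equiv), −78 to −40 °C; BBr3 (9 equiv), −78 °C to rt; then THF/H2O (1:1), 0 °C to rt, dilute
Reagents that add atoms: water, O
Why: Proposed new method: a one-pot, phenol-gated formal hydroxylation of an aryl methyl group merged with global O-demethylation, in which the benzylic C–O bond of the target is made last. The only free phenol of 5 has Br and OMe at both ortho positions, so Br2 at −78 °C attacks the para carbon that bears CH3 (ipso-bromination) and gives bromodienone 6 (racemic; its sp3 centre is destroyed in the next event), and the oxidant is fully consumed before any oxidisable catechol exists. The hindered amine then takes up the HBr of the bromination and removes HBr from 6 across the C4–CH3 bond to give para-quinone methide 7; from this point no free acid is present, so reversal or migration of bromine into ring A is shut off, and the bridging CH2 cannot react this way because it is para only to OMe groups. BBr3 adds across 7 in 1,6-fashion (O–B, C–Br) to give 8 and cleaves the three aryl methyl ethers to 9. Water finally hydrolyses the boron esters and replaces the benzylic bromide by SN1 through the para-hydroxybenzyl cation, forming the C–O bond of 10. Closest known reaction types: the quinobromide and para-quinone methide chemistry of 2,6-di-tert-butyl-4-methylphenol (ipso-bromination, base-induced dehydrobromination), BBr3 cleavage of aryl methyl ethers, and solvolysis of para-hydroxybenzyl halides; to my knowledge these have not been telescoped in this way or applied to an unhindered guaiacol-type diarylmethane.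

## Compound list

1 | 2-methoxy-4-methylphenol (creosol) | Cc1ccc(O)c(OC)c1 | starting material
2 | 2-bromo-6-methoxy-4-methylphenol | Cc1cc(Br)c(O)c(OC)c1 | intermediate
3 | 3-bromo-4,5-dimethoxybenzaldehyde | O=Cc1cc(Br)c(OC)c(OC)c1 | starting material
4 | (3-bromo-4,5-dimethoxyphenyl)methanol | OCc1cc(Br)c(OC)c(OC)c1 | intermediate
5 | 2-bromo-3-[(3-bromo-4,5-dimethoxyphenyl)methyl]-6-methoxy-4-methylphenol | Cc1cc(OC)c(O)c(Br)c1Cc1cc(Br)c(OC)c(OC)c1 | intermediate
6 | 2,4-dibromo-3-[(3-bromo-4,5-dimethoxyphenyl)methyl]-6-methoxy-4-methylcyclohexa-2,5-dien-1-one (racemic) | CC1(Br)C=C(OC)C(=O)C(Br)=C1Cc1cc(Br)c(OC)c(OC)c1 | intermediate (not isolated)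
7 | 2-bromo-3-[(3-bromo-4,5-dimethoxyphenyl)methyl]-6-methoxy-4-methylidenecyclohexa-2,5-dien-1-one | C=C1C=C(OC)C(=O)C(Br)=C1Cc1cc(Br)c(OC)c(OC)c1 | intermediate (not isolated)
8 | 2-bromo-4-(bromomethyl)-3-[(3-bromo-4,5-dimethoxyphenyl)methyl]-6-methoxyphenol (held as its O-boron ester) | BrCc1cc(OC)c(O)c(Br)c1Cc1cc(Br)c(OC)c(OC)c1 | intermediate (not isolated)
9 | 3-bromo-5-(bromomethyl)-4-[(3-bromo-4,5-dihydroxyphenyl)methyl]benzene-1,2-diol (held as its boron esters) | BrCc1cc(O)c(O)c(Br)c1Cc1cc(O)c(O)c(Br)c1 | intermediate (not isolated)
10 | 5-hydroxyisoavrainvilleol, 3-bromo-4-[(3-bromo-4,5-dihydroxyphenyl)methyl]-5-(hydroxymethyl)benzene-1,2-diol (achiral) | OCc1cc(O)c(O)c(Br)c1Cc1cc(O)c(O)c(Br)c1 | target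

## Step count and risks

Total step count: 4. Longest linear sequence: 3 steps (1 to 2 to 5 to 10; the branch 3 to 4 to 5 to 10 is equally long).

**Step 4 (the proposed new method) is the most likely to fail.** Br2 could brominate ring B, the quinone methide 7 could oligomerise, or the benzylic bromides 8 and 9 could alkylate the electron-rich rings under BBr3. The fallback uses known chemistry, sets out from 5 and comes back at 9, at the cost of one extra step. DDQ (1.05 equiv) in MeOH at rt abstracts hydride from the methyl group para to the free phenol and methanol adds 1,6; this is the established DDQ benzylic methoxylation of para-cresols. It gives the isolable ether 2-bromo-3-[(3-bromo-4,5-dimethoxyphenyl)methyl]-6-methoxy-4-(methoxymethyl)phenol F1. In a separate operation BBr3 in CH2Cl2 (−78 °C to rt) cleaves the three aryl methyl ethers and converts the methoxymethyl group into the bromomethyl group, which is 9. Aqueous THF then gives 10 as in the main route.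

**Step 3 is the second risk.** Attack ortho instead of para to the OMe of 2, or a second benzylation on ring B, would give mixtures. The fallback sets out from 2 and 4 and comes back at 5, replacing the electrophilic substitution by a cross-coupling. NIS with catalytic CF3CO2H in MeCN iodinates 2 para to the methoxy group to give 2-bromo-3-iodo-6-methoxy-4-methylphenol F2. PBr3 in CH2Cl2 at 0 °C converts 4 into 1-bromo-5-(bromomethyl)-2,3-dimethoxybenzene F3. Zinc dust with LiCl in THF inserts into the benzylic C–Br bond of F3 to give [(3-bromo-4,5-dimethoxyphenyl)methyl]zinc bromide F4. Negishi coupling of F2 with F4 (slow addition, Pd(OAc)2 2 mol%, SPhos 4 mol%, THF, rt) takes place only at the C–I bond, because zerovalent palladium inserts into aryl iodides far faster than into aryl bromides, and gives 5.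

**Step 1 is the third risk.** Bromination para to the OMe group, or dibromination, would give the wrong ring-A pattern. The fallback does not set out from 1 but from purchased 3-bromo-4-hydroxy-5-methoxybenzaldehyde (5-bromovanillin) F5, in which bromine already sits ortho to OH, and comes back at 2. Ionic hydrogenation with Et3SiH (3 equiv) in CF3CO2H/CH2Cl2 at 0 °C to rt reduces the formyl group to methyl and gives 2.

## Further compounds

F1 | step 4 | 2-bromo-3-[(3-bromo-4,5-dimethoxyphenyl)methyl]-6-methoxy-4-(methoxymethyl)phenol | COCc1cc(OC)c(O)c(Br)c1Cc1cc(Br)c(OC)c(OC)c1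
F2 | step 3 | 2-bromo-3-iodo-6-methoxy-4-methylphenol | Cc1cc(OC)c(O)c(Br)c1I
F3 | step 3 | 1-bromo-5-(bromomethyl)-2,3-dimethoxybenzene | BrCc1cc(Br)c(OC)c(OC)c1
F4 | step 3 | [(3-bromo-4,5-dimethoxyphenyl)methyl]zinc bromide | Br[Zn]Cc1cc(Br)c(OC)c(OC)c1
F5 | step 1 | 3-bromo-4-hydroxy-5-methoxybenzaldehyde (5-bromovanillin) | O=Cc1cc(Br)c(O)c(OC)c1
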